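**Retrosynthetic overview**

- Each ring (numbered C1=O, C2–OH, C3–chain, C4=O, C5–OCH3, C6–CH3) has its C1 and C5 oxygens meta to the C3 chain with the C6 methyl between them: a 2-methyl-5-alkylresorcinol hidden in a quinone.
- The C2 hydroxyl (epoxide of C2=C3, then acid) and the C4 carbonyl (para-oxidation of the C1 phenol) are removed first, leading back to bis(3-methoxy-2-methylphenol) 11 and, through its dihydro form 10, to bis(2-methylcyclohexane-1,3-dione) 9.
- Both six-membered rings are then cut at C2–C3 (Michael) and C5–C6 (Claisen), giving bis-enoate 4 and two molecules of methyl 3-oxopentanoate 5. The two carbocycles form in the same operation; there is no other ring-forming step.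
- Bis-enoate 4 comes from hexadecane-1,16-diol 1 by oxidation and double Horner–Wadsworth–Emmons olefination.

Key step: step 3

Remark: the target has no stereocentre and is taken as the 2-hydroxy-1,4-quinone tautomer drawn; the stereoisomer mixtures at 7, 10 and 13 are carried forward unseparated because every sp3 centre is erased later.

**Route**

Step 1
Reactants: 1 hexadecane-1,16-diol
Product: 2 hexadecanedial
Conditions: PhI(OAc)2 (2.4 equiv), 2,2,6,6-tetramethylpiperidin-1-oxyl (0.2 equiv), CH2Cl2, rt
Reagents that add atoms: none
Why: Nitroxyl-catalysed alcohol oxidation with PhI(OAc)2 as terminal oxidant stops at the aldehyde in anhydrous CH2Cl2, and the sparingly soluble diol should dissolve as it is consumed; the dialdehyde is used crude.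

Step 2
Reactants: 2 hexadecanedial; 3 trimethyl phosphonoacetate
Product: 4 dimethyl (2E,18E)-icosa-2,18-dienedioate
Conditions: 3 (2.3 equiv), NaH (2.3 equiv), THF, 0 °C to rt
Reagents that add atoms: trimethyl phosphonoacetate (3), COC(=O)CP(=O)(OC)OC
Why: Horner–Wadsworth–Emmons olefination of an aliphatic aldehyde with a stabilised phosphonate anion should give the E-enoate at both ends; the alkene geometry is not carried into the target.

Step 3
Reactants: 4 dimethyl (2E,18E)-icosa-2,18-dienedioate; 5 methyl 3-oxopentanoate
Product: 7 dimethyl 6,6'-(tetradecane-1,14-diyl)bis(3-methyl-2,4-dioxocyclohexane-1-carboxylate), via bis-Michael adduct 6 (not isolated)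
Conditions: 5 (2.5 equiv), NaOCH3 (2.6 equiv), CH3OH/THF, reflux; then cold 1 M HCl
Reagents that add atoms: methyl 3-oxopentanoate (5), CCC(=O)CC(=O)OC
Why: NaOCH3 deprotonates the CH2 between the two carbonyls of 5, and this enolate adds to the β-carbon of each enoate (Michael addition, forming C2–C3 of the target numbering) to give 6. Under the same equilibrating conditions the ethyl-ketone CH2 of 6 is enolised and attacks the ester carbonyl that came from the enoate, expelling methoxide (intramolecular Claisen condensation of the Dieckmann type, forming C5–C6). Each of the two rings closes in the 6-exo-trig mode, and the closest known reaction is the dihydroresorcinol synthesis from a crotonate and an acetoacetate, here with a propionyl donor so that the C-methyl is built in. The three sp3 stereocentres created per ring are not controlled (the trans arrangement of ester and chain is expected under equilibration), and none is needed, because the ester-bearing carbon is cleared in step 4 and the ring is aromatised in step 6. Regiochemistry is secured by the substrate: only the doubly activated CH2 of 5 is acidic enough to act as Michael donor, and only the ethyl CH2 can reach the ester through a six-membered transition state. Both reversible steps are pulled forward by deprotonation of the 2-methyl-1,3-dione product, and the excess of 5 should keep a Michael adduct from adding to a second enoate.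

Step 4
Reactants: 7 dimethyl 6,6'-(tetradecane-1,14-diyl)bis(3-methyl-2,4-dioxocyclohexane-1-carboxylate)
Product: 9 5,5'-(tetradecane-1,14-diyl)bis(2-methylcyclohexane-1,3-dione), via bis-keto acid 8 (not isolated)
Conditions: NaOH (aq), CH3OH, reflux; then HCl to pH 1, reflux
Reagents that add atoms: none
Why: Ester saponification followed by acid-promoted decarboxylation of the cyclic β-keto acid is the standard finish of a dihydroresorcinol synthesis; the 2-methyl-1,3-dione is protected as its enolate during the basic stage.

Step 5
Reactants: 9 5,5'-(tetradecane-1,14-diyl)bis(2-methylcyclohexane-1,3-dione)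
Product: 10 5,5'-(tetradecane-1,14-diyl)bis(3-methoxy-2-methylcyclohex-2-en-1-one)
Conditions: CH3OH, 4-CH3C6H4SO3H·H2O (cat.), toluene, reflux, 3 Å molecular sieves
Reagents that add atoms: methanol, CO
Why: Acid-catalysed enol ether formation on the vinylogous acid differentiates the two ring oxygens; each dione ring is mirror-symmetric through its methyl- and chain-bearing carbons, so only one constitution can form, and the chain-bearing stereocentre that appears in each ring (uncontrolled, racemic plus meso) is erased in step 6.

Step 6
Reactants: 10 5,5'-(tetradecane-1,14-diyl)bis(3-methoxy-2-methylcyclohex-2-en-1-one)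
Product: 11 5,5'-(tetradecane-1,14-diyl)bis(3-methoxy-2-methylphenol)
Conditions: Pd(OCOCF3)2 (10 mol%), 2-(dimethylamino)pyridine (20 mol%), 4-CH3C6H4SO3H·H2O (40 mol%), O2 (1 atm), DMSO, 80 °C
Reagents that add atoms: none
Why: Aerobic dehydrogenation of a cyclohexenone catalysed by divalent palladium: a palladium enolate at the α' CH2 undergoes β-hydride elimination toward the chain-bearing CH, tautomerisation then delivers the phenol, and O2 reoxidises zerovalent palladium.

Step 7
Reactants: 11 5,5'-(tetradecane-1,14-diyl)bis(3-methoxy-2-methylphenol)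
Product: 12 5,5'-(tetradecane-1,14-diyl)bis(3-methoxy-2-methylcyclohexa-2,5-diene-1,4-dione)
Conditions: (KSO3)2NO (5 equiv), KH2PO4, (n-C4H9)4N·HSO4 (cat.), CH2Cl2/H2O, rt
Reagents that add atoms: Fremy's salt (potassium nitrosodisulfonate), [K+].[K+].[O]N(S(=O)(=O)[O-])S(=O)(=O)[O-]
Why: Teuber oxidation: one equivalent of the nitroxyl radical abstracts the phenolic hydrogen, a second couples through oxygen at the unsubstituted para carbon (C4, between chain and methoxy), and loss of imidodisulfonate gives the para-quinone.

Step 8
Reactants: 12 5,5'-(tetradecane-1,14-diyl)bis(3-methoxy-2-methylcyclohexa-2,5-diene-1,4-dione)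
Product: 13 1,1'-(tetradecane-1,14-diyl)bis(3-methoxy-4-methyl-7-oxabicyclo[4.1.0]hept-3-ene-2,5-dione)
Conditions: 30% aq H2O2, Na2CO3, THF/H2O, 0 °C, short reaction time
Reagents that add atoms: hydrogen peroxide, OO
Why: Weitz–Scheffer nucleophilic epoxidation: hydroperoxide anion adds to the unsubstituted carbon of the chain-bearing C2=C3 double bond and the enolate closes onto the O–O bond, whereas the methoxy-donated, tetrasubstituted C5=C6 double bond is far less electrophilic; each epoxide is necessarily cis-fused, the relation between the two rings is uncontrolled, and all four stereocentres disappear in step 9.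

Step 9
Reactants: 13 1,1'-(tetradecane-1,14-diyl)bis(3-methoxy-4-methyl-7-oxabicyclo[4.1.0]hept-3-ene-2,5-dione)
Product: 14 3,3'-(tetradecane-1,14-diyl)bis(2-hydroxy-5-methoxy-6-methylcyclohexa-2,5-diene-1,4-dione)
Conditions: conc. H2SO4, 0 °C to rt, 15 min; then ice-water
Reagents that add atoms: none
Why: Acid-catalysed isomerisation of a 2,3-epoxy-1,4-quinone to a 2-hydroxy-1,4-quinone (as in the conversion of 2-methyl-1,4-naphthoquinone oxide into its hydroxyquinone): the protonated epoxide ionises at the tertiary chain-bearing carbon and loss of the proton from the CH–O carbon gives the vinylogous acid, which leaves the hydroxyl on C2 next to the chain.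

**Compound list**

1 | hexadecane-1,16-diol | OCCCCCCCCCCCCCCCCO | starting material
2 | hexadecanedial | O=CCCCCCCCCCCCCCCC=O | intermediate
3 | trimethyl phosphonoacetate | COC(=O)CP(=O)(OC)OC | starting material
4 | dimethyl (2E,18E)-icosa-2,18-dienedioate | COC(=O)/C=C/CCCCCCCCCCCCCC/C=C/C(=O)OC | intermediate
5 | methyl 3-oxopentanoate | CCC(=O)CC(=O)OC | starting material
6 | dimethyl 3,18-bis(1-methoxy-1,3-dioxopentan-2-yl)icosanedioate (bis-Michael adduct, stereoisomer mixture, formed in the flask, not isolated) | CCC(=O)C(C(=O)OC)C(CC(=O)OC)CCCCCCCCCCCCCCC(CC(=O)OC)C(C(=O)OC)C(=O)CC | intermediate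
7 | dimethyl 6,6'-(tetradecane-1,14-diyl)bis(3-methyl-2,4-dioxocyclohexane-1-carboxylate) (mixture of stereoisomers and enol tautomers) | COC(=O)C1C(=O)C(C)C(=O)CC1CCCCCCCCCCCCCCC1CC(=O)C(C)C(=O)C1C(=O)OC | intermediate
8 | 6,6'-(tetradecane-1,14-diyl)bis(3-methyl-2,4-dioxocyclohexane-1-carboxylic acid) (bis-keto acid, formed in the flask, not isolated) | OC(=O)C1C(=O)C(C)C(=O)CC1CCCCCCCCCCCCCCC1CC(=O)C(C)C(=O)C1C(=O)O | intermediate
9 | 5,5'-(tetradecane-1,14-diyl)bis(2-methylcyclohexane-1,3-dione) (keto form drawn) | CC1C(=O)CC(CC1=O)CCCCCCCCCCCCCCC1CC(=O)C(C)C(=O)C1 | intermediate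
10 | 5,5'-(tetradecane-1,14-diyl)bis(3-methoxy-2-methylcyclohex-2-en-1-one) (racemic and meso diastereomers) | COC1=C(C)C(=O)CC(C1)CCCCCCCCCCCCCCC1CC(=O)C(C)=C(OC)C1 | intermediate
11 | 5,5'-(tetradecane-1,14-diyl)bis(3-methoxy-2-methylphenol) | COc1c(C)c(O)cc(c1)CCCCCCCCCCCCCCc1cc(O)c(C)c(OC)c1 | intermediate
12 | 5,5'-(tetradecane-1,14-diyl)bis(3-methoxy-2-methylcyclohexa-2,5-diene-1,4-dione) | COC1=C(C)C(=O)C=C(C1=O)CCCCCCCCCCCCCCC1=CC(=O)C(C)=C(OC)C1=O | intermediate
13 | 1,1'-(tetradecane-1,14-diyl)bis(3-methoxy-4-methyl-7-oxabicyclo[4.1.0]hept-3-ene-2,5-dione) (cis-fused epoxides, diastereomer mixture) | COC1=C(C)C(=O)C2OC2(C1=O)CCCCCCCCCCCCCCC12OC1C(=O)C(C)=C(OC)C2=O | intermediate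
14 | 3,3'-(tetradecane-1,14-diyl)bis(2-hydroxy-5-methoxy-6-methylcyclohexa-2,5-diene-1,4-dione) (no stereocentres) | COC1=C(C)C(=O)C(O)=C(CCCCCCCCCCCCCCC2=C(O)C(=O)C(C)=C(OC)C2=O)C1=O | target

**Step count**

Total steps: 9. Longest linear sequence: 9 steps (from hexadecane-1,16-diol 1).

**Steps most likely to fail and fallbacks**

Step 3 (key step). The risks are incomplete annulation at the second chain end, reversal of the Michael addition, addition of a Michael adduct to a second enoate leading to oligomers, and methoxide cleavage of the keto ester before ring closure. The fallback sets out from dialdehyde 2. A double Wittig olefination with 1-(triphenylphosphoranylidene)butan-2-one (toluene, 80 °C) should give the bis-enone (4E,20E)-tetracosa-4,20-diene-3,22-dione F1. Dimethyl malonate and NaOCH3 in CH3OH at reflux then add to each enone β-carbon to give the bis-malonate adduct tetramethyl 2,2'-(3,22-dioxotetracosane-5,20-diyl)dipropanedioate F2. Its ethyl-ketone CH2 closes onto one malonate ester (the enone/malonate resorcinol synthesis, with a more reactive acceptor and a better-behaved donor), and acidification delivers 7, where the route is rejoined.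

Step 6. The risks are slow palladation of the electron-rich vinylogous ester, acid-mediated loss of the enol ether through the water formed (which would remove the differentiation of the two oxygens), and catalyst decomposition before both rings are aromatised. The fallback sets out from 10. Kinetic α'-deprotonation with LiN(iPr)2 (THF, −78 °C) and trapping with PhSeCl should give 5,5'-(tetradecane-1,14-diyl)bis[3-methoxy-2-methyl-6-(phenylselanyl)cyclohex-2-en-1-one] F3. Oxidation with excess H2O2 (CH2Cl2/pyridine, 0 °C to rt) triggers selenoxide syn-elimination toward the chain-bearing carbon and tautomerisation to 11, where the route is rejoined.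

Step 8. The risks are attack of hydroperoxide or hydroxide at the methoxy-bearing carbon with loss of the methyl ether, premature base-induced opening of the epoxide followed by oxidative degradation of the hydroxyquinone anion, and, in the following acid step, hydrolysis of the vinylogous methyl ester. The fallback sets out from 12 and replaces steps 8 and 9. Thiele–Winter acetoxylation (Ac2O, BF3·OEt2) adds acetate at the only unsubstituted ring carbon and should give 3,3'-(tetradecane-1,14-diyl)bis(5-methoxy-6-methylbenzene-1,2,4-triyl) hexaacetate F4. Acid methanolysis under argon (HCl, CH3OH) gives 3,3'-(tetradecane-1,14-diyl)bis(5-methoxy-6-methylbenzene-1,2,4-triol) F5. After removal of the methanol, oxidation with air or aqueous FeCl3 gives 14 directly.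

**Further compounds**

F1 | step 3 | (4E,20E)-tetracosa-4,20-diene-3,22-dione | CCC(=O)/C=C/CCCCCCCCCCCCCC/C=C/C(=O)CC
F2 | step 3 | tetramethyl 2,2'-(3,22-dioxotetracosane-5,20-diyl)dipropanedioate | CCC(=O)CC(C(C(=O)OC)C(=O)OC)CCCCCCCCCCCCCCC(CC(=O)CC)C(C(=O)OC)C(=O)OC
F3 | step 6 | 5,5'-(tetradecane-1,14-diyl)bis[3-methoxy-2-methyl-6-(phenylselanyl)cyclohex-2-en-1-one] | COC1=C(C)C(=O)C([Se]c2ccccc2)C(C1)CCCCCCCCCCCCCCC1CC(OC)=C(C)C(=O)C1[Se]c1ccccc1
F4 | step 8 | 3,3'-(tetradecane-1,14-diyl)bis(5-methoxy-6-methylbenzene-1,2,4-triyl) hexaacetate | COc1c(C)c(OC(C)=O)c(OC(C)=O)c(c1OC(C)=O)CCCCCCCCCCCCCCc1c(OC(C)=O)c(OC(C)=O)c(C)c(OC)c1OC(C)=O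
F5 | step 8 | 3,3'-(tetradecane-1,14-diyl)bis(5-methoxy-6-methylbenzene-1,2,4-triol) | COc1c(C)c(O)c(O)c(c1O)CCCCCCCCCCCCCCc1c(O)c(O)c(C)c(OC)c1O
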